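A straight fall of Sub is easily run on down to zero, but a line read from one run does not show how the last fraction of the charge goes.

| flask | Sub | Ptn | Spx | remark | time |
|---|---|---|---|---|---|
| teal | 34 mM | 200 mM | 3.4 mM | run made earlier |  |
| amber | 34 mM | 1100 mM | 3.4 mM | run made earlier |  |
| Friday's | 34 mM | 170 mM | 3.4 mM |  | 8.0 min |
| Tuesday's | 34 mM | 340 mM | 3.4 mM |  | 8.0 min |
| Sunday's | 34 mM | 680 mM | 3.4 mM |  | 8.0 min |

| run | time / min | Sub / % | Prd / % |
|---|---|---|---|
| teal | 0.667 | 93 | 3 |
| teal | 2.00 | 76 | 12 |
| teal | 4.00 | 58 | 25 |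
| teal | 6.00 | 37 | 31 |
| teal | 8.00 | 24 | 42 |
| amber | 0.667 | 62 | 20 |
| amber | 1.33 | 30 | 45 |
| amber | 2.50 | 12 | 72 |
| amber | 4.00 | 1 | 87 |
| amber | 8.00 | 1 | 101 |

(readings scatter by 1.5 percentage points)

1. part of the Sub that has reacted at the end, Friday's
2. part of the Sub that has reacted at the end, Tuesday's
3. part of the Sub that has reacted at the end, Sunday's
4. what raising the concentration of Ptn from its lowest to its highest value here does to the part of the Sub that has reacted (changes below 5 percentage points count as none) (it rises / it falls / no change)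

- a reading or a percentage of Prd counts all its forms, free or not
- what has gone from Sub into another species counts as reacted, even if it can come back

Start with what the runs share. Amber's first reading loses Sub 6.00 times as fast as teal's average over its whole run, and amber has 5.50 times teal's Ptn. So I let the fraction reacted follow Ptn × time, and I anchor it on teal's last reading, 24% of the Sub left at 8.00 min, which has the same time as the new flasks.

Now take two extremes. If the loss is zero order in Sub, the fraction reacted grows in a straight line, and you get the crossing charge, the Ptn charge that just finishes the Sub at 8.0 min: 263 mM. Friday's fraction reacted is then its charge over the crossing charge, 64.6%, while Tuesday's and Sunday's, with more Ptn than the crossing charge, finish within the time in this extreme.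

If the loss is instead pseudo-first-order, the fraction left decays exponentially through the same anchor. That gives 70.3% for Friday's, 91.2% for Tuesday's and 99.2% for Sunday's. An order between zero and one, drawn through the same anchor, falls between the two, so that is my bracket. One reading stands outside it: amber at 2.50 min has 12% of its Sub left where the exponential gives 8.60%, with a scatter of 1.5 percentage points.

The forecast says 68%, 88% and 99%, and of the trend it rises, on the grounds that “The two runs fall on one curve against Ptn × time”. Its Tuesday's figure stands below my bracket.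

The flasks give 66.5% for Friday's, 93.7% for Tuesday's and 99.5% for Sunday's, and of the trend it rises, by 33 points.

    2 Imd2 → Zed3 (k = 6.20 × 10⁶ M⁻¹ s⁻¹)
    Ptn + Prd ⇌ Ptn.Prd, settled at all times (K = 3.81 M⁻¹)
    Sub + Prd → Sub.Prd (k = 0.0430 M⁻¹ s⁻¹)
    Spx → 2 Spx2 (k = 4.05 × 10⁻⁴ s⁻¹)
    Sub + Spx2 → Spx3 + Imd (k = 4.06 × 10⁵ M⁻¹ s⁻¹)
    Sub + Imd2 → Lvg + Imd (k = 69500 M⁻¹ s⁻¹)
    Imd → Zed (k = 12.8 s⁻¹)
    2 Imd → Zed2 (k = 6.00 × 10⁸ M⁻¹ s⁻¹)
    Ptn + Imd → Prd + Imd2 (k = 4310 M⁻¹ s⁻¹)
    Sub + Lvg ⇌ Sub.Lvg, settled at all times (K = 79.4 M⁻¹)

Tuesday's still holds 6.3% of its Sub at 8.00 min, although its Ptn charge lies above the crossing charge. Sunday's read at 2.0 min has the Ptn × time of Friday's, so the crossing charge gives it 64.6%, and that flask has reacted 64.3%.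

(The data were computed on assumed constants.)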